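Readings and results are simulated from invented constants, and the scatter is random.

Cedar, the run with the most free catalyst, was where I started. The flask lay between cedar and alder in free catalyst.

| flask | starting material | reagent | free catalyst | remark |
|---|---|---|---|---|
| alder | 0.050 M | 0.15 M | 6.7 mM | run made earlier |
| cedar | 0.050 M | 0.15 M | 15 mM | run made earlier |
| elm | 0.10 M | 0.15 M | 10 mM | run made earlier |
| flask | 0.050 M | 0.150 M | 10 mM |  |

| run | time / d | product / % |
|---|---|---|
| alder | 0.417 | 4 |
| alder | 0.625 | 4 |
| alder | 1.04 | 5 |
| alder | 1.67 | 5 |
| alder | 3.00 | 14 |
| alder | 5.00 | 21 |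
| cedar | 0.833 | 4 |
| cedar | 1.67 | 9 |
| cedar | 2.50 | 14 |
| cedar | 3.00 | 17 |
| cedar | 4.00 | 20 |
| cedar | 5.00 | 25 |
| elm | 0.417 | 0 |
| elm | 0.833 | 6 |
| elm | 1.25 | 3 |
| elm | 2.50 | 11 |
| elm | 5.00 | 18 |

(readings scatter by 2 percentage points)

- the analysis behind the earlier runs scatters by 2 percentage points, standard deviation
- no earlier run changes the charge of reagent; that part of a forecast is a guess

- apparent order in reagent when 50% of the starting material are converted (percent change of the rate of making product for one percent more reagent charged)
- apparent order in free catalyst when 50% of the starting material are converted (percent change of the rate of making product for one percent more free catalyst charged)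

I worked in logarithms. Alder and cedar held 21% and 25% at 5.00 d, which gave me 0.216 as the catalyst slope, the change of ln(product) per change of ln(free catalyst charged) at equal time. Those readings differ by 4 percentage points, with 2 points of scatter on each, so the slope was a weak reading.

Then I laid out the times. At 0.833 d, cedar's 4% barely stood clear of the scatter. At 5.00 d the readings ended. At a constant pace, 50% conversion lay at 10.0 d for cedar and 11.9 d for alder. By the slope it lay at 10.9 d for the flask, which is later than any reading. The question therefore lay 1.12 powers of ten above the first rung, beyond the readings.

The forecast gave 0.7 in reagent and 0.3 in free catalyst, saying “This weak dependence suggests saturation or a catalyst resting state such as a dimer”. My slope was lower than its catalyst figure.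

The flask gave 0.0028 in reagent and 0.53 in free catalyst, at 14.4 d, later than my 10.9 d.

    reagent + free catalyst → catalyst intermediate A (k = 11.0 L mol⁻¹ h⁻¹)
    catalyst intermediate A → catalyst intermediate B (k = 0.800 h⁻¹)
    starting material + catalyst intermediate B ⇌ catalyst intermediate C (K = 25.0 L mol⁻¹, k = 6.30 L mol⁻¹ h⁻¹)
    catalyst intermediate C → free catalyst + product (k = 0.230 h⁻¹)
    2 catalyst intermediate B ⇌ resting dimer, settled at all times (K = 10000 L mol⁻¹)

Applied to cedar's 20% at 4.00 d, my slope gave the flask 18.3% of product against the 16.8% that stood in it; applied to cedar's 17% at 3.00 d, it gave alder 14.3% against alder's reading of 14%. In the flask, by 1.60 d the step of reagent with free catalyst had 52% of its turnover up to 8.00 d behind it, and the step of starting material with catalyst intermediate B 24% of its own; the resting dimer, the resting state, held 87.4% of the catalyst charged at 0.800 d. At 80.0 d the flask held 97.9% product, with 60.7% of the reagent left.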